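**Retrosynthetic overview**

- Own numbering: C1 = CH(OAc) next to the quaternary carbon, C2 = CH2, C3 = C(CH3)(OAc), C4 = CH2, C5 = ring-fusion CH, C6 = CH2, C7 = C=O, C8=C9 = enone C=C, C10, C11, N12, C13–C15, C16 = quaternary carbon. Ring A = cyclohexane (C1–C5, C16), ring B = cyclopentanone (C5–C8, C16), ring C = azonine (C8–C16).
- Ring A is cut at C2–C3 and C5–C16: a [3+3] Michael/aldol-condensation between the extended dienolate of acetyl-azonine 7 (C16–C1–C2 unit) and enone 10 (C3–C4–C5 unit). The enabling feature is that C16 is at once α to the oxygenated C1 and allylic to the C8=C9 double bond of ring C, while C1 and C3 carry 1,3-oxygen (aldol retron) and C5 is β to C3.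
- Ring order: C first (symmetric azonine 5 from cycloocta-1,5-diene), then A (key step, which also places the olefin at C8=C9), then B last (carbonyl-ene closure C7–C8 onto that olefin, then oxidation and isomerisation to the enone).
- The syn-1,3-diacetate comes from the ring A enone by Luche reduction, hydroxyl-directed epoxidation and hydride opening; N-Ts is exchanged for N-CHO at the diol stage.

Key step: step 6

Remark: 8 and 9 are taken as commercial. C7 and C8 are stereocentres only temporarily (21, 22) and are left undefined because both are lost in step 15.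

**Step 1**
Reactants: 1 (1Z,5Z)-cycloocta-1,5-diene
Product: 2 (4Z)-oct-4-ene-1,8-diol
Conditions: O3 (1.0 equiv), CH2Cl2/MeOH, −78 °C; then NaBH4, −78 °C → rt
Reagents that add atoms: ozone, O=[O+][O-]
Why: One equivalent of ozone should cleave one of the two equivalent cis double bonds (ozonolysis with reductive work-up), and the remaining Z-olefin is carried unchanged into the diol.

**Step 2**
Reactants: 2 (4Z)-oct-4-ene-1,8-diol
Product: 3 (4Z)-oct-4-ene-1,8-diyl dimethanesulfonate
Conditions: MsCl, Et3N, CH2Cl2, 0 °C
Reagents that add atoms: methanesulfonyl chloride, CS(=O)(=O)Cl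
Why: Sulfonylation of the two primary alcohols should be fast and clean and turns both chain ends into leaving groups.

**Step 3**
Reactants: 3 (4Z)-oct-4-ene-1,8-diyl dimethanesulfonate; 4 4-methylbenzenesulfonamide
Product: 5 (5Z)-1-(4-methylbenzenesulfonyl)-2,3,4,7,8,9-hexahydro-1H-azonine
Conditions: Cs2CO3, DMF, 60 °C, slow addition (high dilution)
Reagents that add atoms: none
Why: Double N-alkylation of the acidic sulfonamide should close the nine-membered ring because the Z-olefin holds the two chain ends on the same side and high dilution suppresses oligomers.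

**Step 4**
Reactants: 5 (5Z)-1-(4-methylbenzenesulfonyl)-2,3,4,7,8,9-hexahydro-1H-azonine
Product: 7 1-[(5E)-1-(4-methylbenzenesulfonyl)-2,3,4,7,8,9-hexahydro-1H-azonin-5-yl]ethan-1-one, via β-chloro ketone 6 (not isolated)
Conditions: AcCl, SnCl4, CH2Cl2, −78 °C; then DBU, 0 °C → rt
Reagents that add atoms: acetyl chloride, CC(=O)Cl
Why: Friedel–Crafts acylation of the symmetric olefin should give one β-chloro ketone whichever olefin carbon is attacked, and E1cB loss of HCl gives the conjugated enone with the ring olefin still cis within the ring.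

**Step 5**
Reactants: 8 3-[(tert-butyldimethylsilyl)oxy]propanal; 9 1-(triphenyl-λ5-phosphanylidene)propan-2-one
Product: 10 (3E)-6-[(tert-butyldimethylsilyl)oxy]hex-3-en-2-one
Conditions: CH2Cl2, 40 °C
Reagents that add atoms: none
Why: Wittig olefination with the stabilised acetonyl ylide should give the E-enone selectively.

**Step 6**
Reactants: 7 acetyl-azonine enone; 10 (3E)-6-[(tert-butyldimethylsilyl)oxy]hex-3-en-2-one
Product: 12 (5S,6S,13Z)-5-[2-(tert-butyldimethylsilyloxy)ethyl]-3-methyl-10-(4-methylbenzenesulfonyl)-10-azaspiro[5.8]tetradeca-2,13-dien-1-one, via Michael adduct 11 (not isolated)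
Conditions: chiral C2-symmetric N-spiro binaphthyl quaternary ammonium bromide (5 mol %), CsOH·H2O, toluene, −30 °C; then KOt-Bu, t-BuOH, 25 °C
Reagents that add atoms: none
Why: Proposed new method: hydroxide removes the γ-hydrogen (C9–H) of 7 at the solid–liquid interface, the extended dienolate (ion-paired with the chiral ammonium cation) adds through its α-carbon C16 to C5 of enone 10 (deconjugative Michael addition: C5–C16 bond, all-carbon quaternary centre, olefin shifted to C8=C9), and after addition of KOt-Bu the C2 enolate of the methyl ketone in 11 attacks the C3 carbonyl and water is lost by E1cB (C2–C3 bond). The closest known reaction types are the Robinson-type Michael/aldol-condensation annulation of α-branched ketones through the more substituted enolate, deconjugative α-alkylation of extended enolates, and chiral ammonium phase-transfer Michael additions of tertiary carbon acids to enones; their combination on a medium-ring dienolate with a β-substituted enone is the new element. Ring A is the only ring closed, by a 6-(enolendo)-exo-trig aldol addition followed by dehydration. C16 and C5 arise together in the Michael step: allylic strain keeps the C2 methyl next to the vinylic C8–H so the enolate oxygen lies on the C15 side, a closed transition state bridges this oxygen and the enone oxygen with C5–H over the nine-membered ring and the C6 chain in the open sector beside sp2 C8, which should place the C6 chain cis to the C8=C9 branch, and the chiral cation shields one face of the planar dienolate so that the antipode of the catalyst selects the (5S,16S) series. The step needs α- rather than γ- or methyl-carbon attack and C2→C3 rather than C3-methyl→C1 aldol closure: thermodynamic deprotonation gives only the extended dienolate, only its α-adduct can close a six-membered ring by aldol condensation, and the C1 carbonyl, flanked by the new quaternary carbon, is a much poorer electrophile than the unhindered C3 methyl ketone.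

**Step 7**
Reactants: 12 spiro enone
Product: 13 (1S,5S,6S,13Z)-5-[2-(tert-butyldimethylsilyloxy)ethyl]-3-methyl-10-(4-methylbenzenesulfonyl)-10-azaspiro[5.8]tetradeca-2,13-dien-1-ol
Conditions: NaBH4, CeCl3·7H2O, MeOH, −78 °C
Reagents that add atoms: none
Why: Luche reduction should be 1,2-selective, and axial hydride attack on the face opposite the pseudo-axial C8=C9 branch at C16 sets C1 with the hydroxyl cis to that branch.

**Step 8**
Reactants: 13 allylic alcohol
Product: 14 syn-2,3-epoxy alcohol (epoxide oxygen on the face of the C1 hydroxyl; C1 R, C2 R, C3 S)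
Conditions: VO(acac)2 (cat.), t-BuOOH, CH2Cl2, 0 °C
Reagents that add atoms: tert-butyl hydroperoxide, CC(C)(C)OO
Why: Hydroxyl-directed vanadium-catalysed epoxidation should deliver oxygen syn to the C1 hydroxyl, which sets C2 and C3, and the allylic C2=C3 olefin reacts much faster than the homoallylic C8=C9 olefin.

**Step 9**
Reactants: 14 syn-epoxy alcohol
Product: 15 (1S,3S,5R,6S,13Z)-5-[2-(tert-butyldimethylsilyloxy)ethyl]-3-methyl-10-(4-methylbenzenesulfonyl)-10-azaspiro[5.8]tetradec-13-ene-1,3-diol
Conditions: LiAlH4, THF, 0 °C → rt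
Reagents that add atoms: none
Why: SN2 hydride opening of the trisubstituted epoxide should occur at the less substituted C2, so the tertiary C3–O bond and its configuration are kept and the syn-1,3-diol results.

**Step 10**
Reactants: 15 N-tosyl diol
Product: 17 (1S,3S,5R,6S,13Z)-5-[2-(tert-butyldimethylsilyloxy)ethyl]-1,3-dihydroxy-3-methyl-10-azaspiro[5.8]tetradec-13-ene-10-carbaldehyde, via secondary amine 16 (not isolated)
Conditions: sodium naphthalenide (NaC10H8), DME, −78 °C; then HCO2Et, 55 °C
Reagents that add atoms: ethyl formate, CCOC=O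
Why: Single-electron reductive cleavage of the N–S bond should spare the isolated olefin, the silyl ether and the alkoxides, and aminolysis of ethyl formate formylates the amine far faster than the secondary and tertiary alcohols.

**Step 11**
Reactants: 17 N-formyl diol
Product: 18 diacetate of 17 (C1 and C3 acetates, configured as in 23)
Conditions: Ac2O, DMAP, Et3N, CH2Cl2, 40 °C
Reagents that add atoms: acetic anhydride, CC(=O)OC(C)=O
Why: DMAP-catalysed acylation should acetylate the secondary alcohol quickly and, with excess reagent and warming, the tertiary alcohol as well, without touching a stereocentre.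

**Step 12**
Reactants: 18 diacetate silyl ether
Product: 19 primary alcohol (C7–OH)
Conditions: HF·pyridine, THF, 0 °C
Reagents that add atoms: none
Why: Fluoride-driven cleavage of the primary silyl ether should leave both acetates and the formamide intact.

**Step 13**
Reactants: 19 primary alcohol
Product: 20 aldehyde (C7 = CHO)
Conditions: Dess–Martin periodinane, NaHCO3, CH2Cl2, 0 °C
Reagents that add atoms: none
Why: Dess–Martin oxidation should stop at the aldehyde under buffered, non-epimerising conditions.

**Step 14**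
Reactants: 20 aldehyde
Product: 21 tricyclic homoallylic alcohol (ring B closed; C7–OH, C8–H, C9=C10 Z)
Conditions: Me2AlCl, CH2Cl2, −78 → −40 °C
Reagents that add atoms: none
Why: In a Lewis-acid-promoted intramolecular carbonyl-ene reaction C7 should bond to C8 with hydrogen transfer from C10, closing ring B cis-fused because the aldehyde arm and the olefinic branch are cis on ring A, whereas attack at C9 would need an allylic hydrogen on the quaternary C16.

**Step 15**
Reactants: 21 homoallylic alcohol
Product: 23 target CNP0137427.1 (1S,3S,5S,16S in the own numbering), via deconjugated ketone 22 (not isolated)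
Conditions: Dess–Martin periodinane, CH2Cl2, rt; then DBU, rt
Reagents that add atoms: none
Why: Oxidation gives the β,γ-unsaturated ketone, and base-mediated isomerisation through the dienolate should move the olefin into conjugation at C8=C9, where the nine-membered ring allows only the in-ring cis olefin, that is the required E-enone.

**Compound list**

1 | (1Z,5Z)-cycloocta-1,5-diene | C1C\C=C/CC\C=C/1 | starting material
2 | (4Z)-oct-4-ene-1,8-diol | OCCC/C=C\CCCO | intermediate
3 | (4Z)-oct-4-ene-1,8-diyl dimethanesulfonate | CS(=O)(=O)OCCC/C=C\CCCOS(C)(=O)=O | intermediate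
4 | 4-methylbenzenesulfonamide | Cc1ccc(cc1)S(N)(=O)=O | starting material
5 | (5Z)-1-(4-methylbenzenesulfonyl)-2,3,4,7,8,9-hexahydro-1H-azonine | Cc1ccc(cc1)S(=O)(=O)N1CCC/C=C\CCC1 | intermediate
6 | 1-[6-chloro-1-(4-methylbenzenesulfonyl)azonan-5-yl]ethan-1-one (racemic, not isolated) | CC(=O)C1CCCN(S(=O)(=O)c2ccc(C)cc2)CCCC1Cl | intermediate
7 | 1-[(5E)-1-(4-methylbenzenesulfonyl)-2,3,4,7,8,9-hexahydro-1H-azonin-5-yl]ethan-1-one | CC(=O)/C1=C/CCCN(S(=O)(=O)c2ccc(C)cc2)CCC1 | intermediate
8 | 3-[(tert-butyldimethylsilyl)oxy]propanal | CC(C)(C)[Si](C)(C)OCCC=O | starting material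
9 | 1-(triphenyl-λ5-phosphanylidene)propan-2-one | CC(=O)C=P(c1ccccc1)(c1ccccc1)c1ccccc1 | starting material
10 | (3E)-6-[(tert-butyldimethylsilyl)oxy]hex-3-en-2-one | CC(=O)/C=C/CCO[Si](C)(C)C(C)(C)C | intermediate
11 | (4R)-4-[(5S,6Z)-5-acetyl-1-(4-methylbenzenesulfonyl)-2,3,4,5,8,9-hexahydro-1H-azonin-5-yl]-6-[(tert-butyldimethylsilyl)oxy]hexan-2-one (Michael adduct, not isolated) | CC(=O)C[C@@H](CCO[Si](C)(C)C(C)(C)C)[C@]1(C(C)=O)/C=C\CCN(S(=O)(=O)c2ccc(C)cc2)CCC1 | intermediate
12 | (5S,6S,13Z)-5-[2-(tert-butyldimethylsilyloxy)ethyl]-3-methyl-10-(4-methylbenzenesulfonyl)-10-azaspiro[5.8]tetradeca-2,13-dien-1-one | O=C1C=C(C)C[C@@H](CCO[Si](C)(C)C(C)(C)C)[C@@]12/C=C\CCN(S(=O)(=O)c3ccc(C)cc3)CCC2 | intermediate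
13 | (1S,5S,6S,13Z)-5-[2-(tert-butyldimethylsilyloxy)ethyl]-3-methyl-10-(4-methylbenzenesulfonyl)-10-azaspiro[5.8]tetradeca-2,13-dien-1-ol | O[C@H]1C=C(C)C[C@@H](CCO[Si](C)(C)C(C)(C)C)[C@@]12/C=C\CCN(S(=O)(=O)c3ccc(C)cc3)CCC2 | intermediate
14 | syn-2,3-epoxy alcohol of 13 (epoxide and C1–OH on the same face) | O[C@H]1[C@H]2O[C@@]2(C)C[C@@H](CCO[Si](C)(C)C(C)(C)C)[C@@]13/C=C\CCN(S(=O)(=O)c4ccc(C)cc4)CCC3 | intermediate
15 | (1S,3S,5R,6S,13Z)-5-[2-(tert-butyldimethylsilyloxy)ethyl]-3-methyl-10-(4-methylbenzenesulfonyl)-10-azaspiro[5.8]tetradec-13-ene-1,3-diol | O[C@H]1C[C@@](C)(O)C[C@@H](CCO[Si](C)(C)C(C)(C)C)[C@@]12/C=C\CCN(S(=O)(=O)c3ccc(C)cc3)CCC2 | intermediate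
16 | N-H amine corresponding to 15 (not isolated) | O[C@H]1C[C@@](C)(O)C[C@@H](CCO[Si](C)(C)C(C)(C)C)[C@@]12/C=C\CCNCCC2 | intermediate
17 | (1S,3S,5R,6S,13Z)-5-[2-(tert-butyldimethylsilyloxy)ethyl]-1,3-dihydroxy-3-methyl-10-azaspiro[5.8]tetradec-13-ene-10-carbaldehyde | O[C@H]1C[C@@](C)(O)C[C@@H](CCO[Si](C)(C)C(C)(C)C)[C@@]12/C=C\CCN(C=O)CCC2 | intermediate
18 | 1,3-diacetate of 17 | CC(=O)O[C@H]1C[C@@](C)(OC(C)=O)C[C@@H](CCO[Si](C)(C)C(C)(C)C)[C@@]12/C=C\CCN(C=O)CCC2 | intermediate
19 | 1,3-diacetoxy-5-(2-hydroxyethyl) N-formyl spirocycle | CC(=O)O[C@H]1C[C@@](C)(OC(C)=O)C[C@@H](CCO)[C@@]12/C=C\CCN(C=O)CCC2 | intermediate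
20 | 1,3-diacetoxy-5-(2-oxoethyl) N-formyl spirocycle | CC(=O)O[C@H]1C[C@@](C)(OC(C)=O)C[C@@H](CC=O)[C@@]12/C=C\CCN(C=O)CCC2 | intermediate
21 | tricyclic homoallylic alcohol (C7–OH, C8–H, C9=C10; C7 and C8 undefined) | CC(=O)O[C@H]1C[C@@](C)(OC(C)=O)C[C@H]2CC(O)C3/C=C\CN(C=O)CCC[C@@]321 | intermediate
22 | tricyclic β,γ-unsaturated ketone (C7=O, C9=C10; not isolated) | CC(=O)O[C@H]1C[C@@](C)(OC(C)=O)C[C@H]2CC(=O)C3/C=C\CN(C=O)CCC[C@@]321 | intermediate
23 | CNP0137427.1 | CC(=O)O[C@H]1C[C@@](C)(OC(C)=O)C[C@H]2CC(=O)/C3=C/CCN(C=O)CCC[C@@]321 | target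

**Totals**

Total step count: 15. Longest linear sequence: 14 (steps 1–4 and 6–15).

**Steps most likely to fail**

Step 6 (Proposed new method). The ion-paired dienolate may be shielded too loosely for useful enantiofacial discrimination, or may add in part through its γ-carbon, so the quaternary centre would form with poor enantio- or regiocontrol. The fallback resolves instead of inducing. From 7 and 10, the annulation is run with an achiral base (KOt-Bu, t-BuOH, 25 °C; Robinson-type Michael/aldol condensation through the thermodynamic dienolate) and should give 12 together with its enantiomer, ent-12 F1. Reduction as in step 7 gives 13 and ent-13 F2. Esterification of the mixture with (S)-O-acetylmandelic acid (DCC, DMAP, CH2Cl2) gives two diastereomeric esters, the (S)-O-acetylmandelate of 13 F3 and the (S)-O-acetylmandelate of ent-13 F4, which are separated by chromatography. Methanolysis of F3 (K2CO3, MeOH) returns the route at 13.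

Step 14. Under the Lewis acid the tertiary acetate may ionise, or the cationic Prins pathway with chloride capture may win over the concerted ene reaction. The fallback closes ring B by a radical instead. From 20, thiol-catalysed radical-chain hydroacylation (tert-dodecanethiol cat., AIBN, benzene, 80 °C; 5-exo cyclisation of the acyl radical onto C8) should give the saturated ring B ketone F5. Thermodynamic silylation (TMSOTf, Et3N, CH2Cl2, 0 °C) gives the more substituted C7=C8 silyl enol ether F6. Saegusa–Ito oxidation with Pd(OAc)2 in MeCN, where a β-hydrogen is available only at C9, returns the route at 23.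

Step 4. The secondary medium-ring carbocation formed on acylation may undergo a transannular hydride shift or cyclisation before chloride capture. The fallback avoids the cation. From 5, mCPBA gives the meso epoxide F7. Opening with lithium acetylide–ethylenediamine complex (LiC≡CH·H2NCH2CH2NH2, DMSO, 60 °C) gives the trans ethynyl alcohol F8. Hydration of the alkyne (HgSO4, H2SO4, aqueous acetone) gives the β-hydroxy methyl ketone F9, and dehydration (TsOH, toluene, reflux) returns the route at 7.

**Further compounds**

F1 | step 6 | ent-12, (5R,6R,13Z)-enantiomer of spiro enone 12 | O=C1C=C(C)C[C@H](CCO[Si](C)(C)C(C)(C)C)[C@]12/C=C\CCN(S(=O)(=O)c3ccc(C)cc3)CCC2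
F2 | step 6 | ent-13, (1R,5R,6R,13Z)-enantiomer of allylic alcohol 13 | O[C@@H]1C=C(C)C[C@H](CCO[Si](C)(C)C(C)(C)C)[C@]12/C=C\CCN(S(=O)(=O)c3ccc(C)cc3)CCC2
F3 | step 6 | (S)-O-acetylmandelate of 13 | CC(=O)O[C@H](C(=O)O[C@H]1C=C(C)C[C@@H](CCO[Si](C)(C)C(C)(C)C)[C@@]12/C=C\CCN(S(=O)(=O)c3ccc(C)cc3)CCC2)c1ccccc1
F4 | step 6 | (S)-O-acetylmandelate of ent-13 | CC(=O)O[C@H](C(=O)O[C@@H]1C=C(C)C[C@H](CCO[Si](C)(C)C(C)(C)C)[C@]12/C=C\CCN(S(=O)(=O)c3ccc(C)cc3)CCC2)c1ccccc1
F5 | step 14 | saturated tricyclic ketone (C7=O, C8–H, C9H2; C8 undefined) | CC(=O)O[C@H]1C[C@@](C)(OC(C)=O)C[C@H]2CC(=O)C3CCCN(C=O)CCC[C@@]321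
F6 | step 14 | C7=C8 trimethylsilyl enol ether of F5 | CC(=O)O[C@H]1C[C@@](C)(OC(C)=O)C[C@H]2CC(O[Si](C)(C)C)=C3CCCN(C=O)CCC[C@@]321
F7 | step 4 | meso cis-5,6-epoxide of azonine 5 | Cc1ccc(cc1)S(=O)(=O)N1CCC[C@H]2O[C@H]2CCC1
F8 | step 4 | trans-6-ethynyl-1-(4-methylbenzenesulfonyl)azonan-5-ol (racemic, one enantiomer drawn) | C#C[C@@H]1CCCN(S(=O)(=O)c2ccc(C)cc2)CCC[C@H]1O
F9 | step 4 | trans-1-[6-hydroxy-1-(4-methylbenzenesulfonyl)azonan-5-yl]ethan-1-one (racemic, one enantiomer drawn) | CC(=O)[C@@H]1CCCN(S(=O)(=O)c2ccc(C)cc2)CCC[C@H]1O
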